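**Retrosynthetic overview**
- Target ⇒ diol by esterifying both secondary hydroxyls with 3-methylbut-2-enoyl chloride; the diol comes from its mono-silyl ether by desilylation.
- C6–O ⇒ hydroxylation of the enolate of a cis-epoxy ketone; the oxirane ⇒ hydroxyl-directed epoxidation of a cis allylic alcohol made by Luche reduction of a carvone-type enone.
- Prenyl terminus ⇒ cross-metathesis of a homoallylic silyl ether with 2-methylbut-2-ene.
- Key C3′–C4′ bond ⇒ intermolecular, reagent-controlled carbonyl allylation (Brown allylboration) of a 2-substituted acrolein (fragment A, from (R)-carvone by allylic chlorination, acetate displacement, methanolysis, oxidation) with an allyl unit (fragment B, allylmagnesium bromide).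
- Ring order: the cyclohexane ring is taken intact from (R)-carvone; the oxirane is the only ring formed (step 9).

Convention: ring carbons are numbered as in carvone (C1 carbonyl, C2 methyl-bearing, C5 side-chain-bearing, C6 the CH2 that becomes the acyloxy carbon); side-chain carbons 1′–7′ as in 6-methylhepta-1,5-dien-2-yl (C3′ is the carbinol carbon); Ipc = isopinocampheyl, TBS = tert-butyldimethylsilyl.

**Route**

Step 1
Reactants: 1 (R)-(−)-carvone
Product: 2 (5R)-5-(3-chloroprop-1-en-2-yl)-2-methylcyclohex-2-en-1-one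
Conditions: Ca(OCl)2, CO2 (dry ice), CH2Cl2/H2O, 0 °C to rt
Reagents that add atoms: calcium hypochlorite, [Ca+2].[O-]Cl.[O-]Cl
Why: Ene-type allylic chlorination by HOCl attacks only the electron-rich isopropenyl group (the enone alkene is inert) and gives the 2-(chloromethyl)allyl unit without touching C5.

Step 2
Reactants: 2 (5R)-5-(3-chloroprop-1-en-2-yl)-2-methylcyclohex-2-en-1-one
Product: 3 2-[(1R)-4-methyl-5-oxocyclohex-3-en-1-yl]prop-2-en-1-yl acetate
Conditions: KOAc, n-Bu4NI (cat.), DMF, 50 °C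
Reagents that add atoms: potassium acetate, [K+].CC([O-])=O
Why: Iodide-assisted SN2 displacement of a primary allylic chloride by acetate, in which the direct and allylic-transposed pathways converge on the same product because the 2-substituted allyl unit is symmetric.

Step 3
Reactants: 3 2-[(1R)-4-methyl-5-oxocyclohex-3-en-1-yl]prop-2-en-1-yl acetate
Product: 4 (5R)-5-(3-hydroxyprop-1-en-2-yl)-2-methylcyclohex-2-en-1-one
Conditions: K2CO3 (0.2 equiv), MeOH, 0 °C
Reagents that add atoms: none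
Why: Base-catalysed transesterification (methanolysis) frees the primary allylic alcohol under conditions too mild to add methoxide to the enone.

Step 4
Reactants: 4 (5R)-5-(3-hydroxyprop-1-en-2-yl)-2-methylcyclohex-2-en-1-one
Product: 5 2-[(1R)-4-methyl-5-oxocyclohex-3-en-1-yl]prop-2-enal
Conditions: Dess–Martin periodinane, CH2Cl2, 0 °C to rt; used at once
Reagents that add atoms: none
Why: Dess–Martin oxidation takes the primary allylic alcohol to the 2-substituted acrolein under non-basic conditions, so the alkene does not migrate into conjugation with C5.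

Step 5
Reactants: 5 2-[(1R)-4-methyl-5-oxocyclohex-3-en-1-yl]prop-2-enal; 6 allylmagnesium bromide
Product: 9 (5R)-5-[(3R)-3-hydroxyhexa-1,5-dien-2-yl]-2-methylcyclohex-2-en-1-one, via B-allyldiisopinocampheylborane 7 (not isolated), via O-boryl adduct 8 (not isolated)
Conditions: (+)-B-methoxydiisopinocampheylborane ((+)-Ipc2BOMe, Ipc groups from (−)-α-pinene), CH2=CHCH2MgBr, Et2O, 0 °C to rt; then 5, −78 °C, 2 h; then HOCH2CH2NH2, rt
Reagents that add atoms: allylmagnesium bromide (compound 6), C=CC[Mg]Br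
Why: Brown asymmetric allylboration (carbonyl allylation) through a closed chair transition state adds the allyl group to the Re face of the aldehyde under reagent control, setting C3′ as R, while at −78 °C the aldehyde reacts far faster than the conjugated ring ketone and the non-oxidative aminoethanol work-up spares the enone.

Step 6
Reactants: 9 (5R)-5-[(3R)-3-hydroxyhexa-1,5-dien-2-yl]-2-methylcyclohex-2-en-1-one
Product: 10 (5R)-5-[(3R)-3-(tert-butyldimethylsilyloxy)hexa-1,5-dien-2-yl]-2-methylcyclohex-2-en-1-one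
Conditions: TBSCl, imidazole, DMF, rt
Reagents that add atoms: tert-butyldimethylsilyl chloride, CC(C)(C)[Si](C)(C)Cl
Why: Imidazole-promoted silylation masks the allylic alcohol for the later hydride, peroxide and enolate steps, and the minor C3′ epimer is removed by chromatography here.

Step 7
Reactants: 10 (5R)-5-[(3R)-3-(tert-butyldimethylsilyloxy)hexa-1,5-dien-2-yl]-2-methylcyclohex-2-en-1-one; 11 2-methylbut-2-ene
Product: 12 (5R)-5-[(3R)-3-(tert-butyldimethylsilyloxy)-6-methylhepta-1,5-dien-2-yl]-2-methylcyclohex-2-en-1-one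
Conditions: second-generation Grubbs catalyst (H2IMes)(PCy3)Cl2Ru=CHPh (5 mol %), 2-methylbut-2-ene/CH2Cl2 (1:1), 40 °C
Reagents that add atoms: 2-methylbut-2-ene (compound 11), CC=C(C)C
Why: Olefin cross-metathesis exchanges the methylene of the only monosubstituted alkene for an isopropylidene group, the hindered 1,1-disubstituted alkene and the electron-poor enone alkene being unreactive.

Step 8
Reactants: 12 (5R)-5-[(3R)-3-(tert-butyldimethylsilyloxy)-6-methylhepta-1,5-dien-2-yl]-2-methylcyclohex-2-en-1-one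
Product: 13 (1R,5R)-5-[(3R)-3-(tert-butyldimethylsilyloxy)-6-methylhepta-1,5-dien-2-yl]-2-methylcyclohex-2-en-1-ol
Conditions: NaBH4, CeCl3·7H2O, MeOH, −78 to −20 °C
Reagents that add atoms: none
Why: Luche 1,2-reduction delivers hydride axially to the enone with the C5 substituent equatorial, giving the pseudo-equatorial C1 alcohol cis to the side chain (C1 R), as in carvone to cis-carveol.

Step 9
Reactants: 13 (1R,5R)-5-[(3R)-3-(tert-butyldimethylsilyloxy)-6-methylhepta-1,5-dien-2-yl]-2-methylcyclohex-2-en-1-ol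
Product: 14 (1R,2R,4S,6S)-4-[(3R)-3-(tert-butyldimethylsilyloxy)-6-methylhepta-1,5-dien-2-yl]-1-methyl-7-oxabicyclo[4.1.0]heptan-2-ol
Conditions: VO(acac)2 (5 mol %), t-BuOOH (decane solution), CH2Cl2, 0 °C to rt
Reagents that add atoms: tert-butyl hydroperoxide, CC(C)(C)OO
Why: Vanadium-catalysed hydroxyl-directed epoxidation delivers oxygen to the ring alkene on the face of the C1 hydroxyl, which is the face of the C5 side chain, setting C2 and C3, while the prenyl and 1,1-disubstituted alkenes have no directing allylic hydroxyl and stay intact.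

Step 10
Reactants: 14 (1R,2R,4S,6S)-4-[(3R)-3-(tert-butyldimethylsilyloxy)-6-methylhepta-1,5-dien-2-yl]-1-methyl-7-oxabicyclo[4.1.0]heptan-2-ol
Product: 15 (1S,4R,6S)-4-[(3R)-3-(tert-butyldimethylsilyloxy)-6-methylhepta-1,5-dien-2-yl]-1-methyl-7-oxabicyclo[4.1.0]heptan-2-one
Conditions: Dess–Martin periodinane, NaHCO3, CH2Cl2, 0 °C to rt
Reagents that add atoms: none
Why: Buffered Dess–Martin oxidation converts the secondary alcohol to the ketone without opening the oxirane or cleaving the silyl ether, and no stereocentre is touched.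

Step 11
Reactants: 15 (1S,4R,6S)-4-[(3R)-3-(tert-butyldimethylsilyloxy)-6-methylhepta-1,5-dien-2-yl]-1-methyl-7-oxabicyclo[4.1.0]heptan-2-one
Product: 17 (1S,3S,4S,6S)-4-[(3R)-3-(tert-butyldimethylsilyloxy)-6-methylhepta-1,5-dien-2-yl]-3-hydroxy-1-methyl-7-oxabicyclo[4.1.0]heptan-2-one, via potassium enolate 16 (not isolated)
Conditions: KN(SiMe3)2, THF, −78 °C; then 2-(phenylsulfonyl)-3-phenyloxaziridine, −78 °C; AcOH quench at −78 °C
Reagents that add atoms: 2-(phenylsulfonyl)-3-phenyloxaziridine (Davis oxaziridine), O=S(=O)(c1ccccc1)N1OC1c1ccccc1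
Why: Davis enolate hydroxylation works here because C6 is the only enolisable position (C2 is quaternary), and the oxaziridine approaches anti to the adjacent C5 side chain and to the oxirane on that same face, giving the 5,6-trans ketol (C6 S) without epoxidising the alkenes.

Step 12
Reactants: 17 (1S,3S,4S,6S)-4-[(3R)-3-(tert-butyldimethylsilyloxy)-6-methylhepta-1,5-dien-2-yl]-3-hydroxy-1-methyl-7-oxabicyclo[4.1.0]heptan-2-one
Product: 18 (1S,3S,4S,6S)-3-hydroxy-4-[(3R)-3-hydroxy-6-methylhepta-1,5-dien-2-yl]-1-methyl-7-oxabicyclo[4.1.0]heptan-2-one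
Conditions: HF·pyridine, pyridine, THF, 0 °C to rt
Reagents that add atoms: none
Why: Buffered fluoride desilylation cleaves the Si–O bond under non-basic conditions that neither epimerise the ketol nor open the electron-poor epoxy ketone.

Step 13
Reactants: 18 (1S,3S,4S,6S)-3-hydroxy-4-[(3R)-3-hydroxy-6-methylhepta-1,5-dien-2-yl]-1-methyl-7-oxabicyclo[4.1.0]heptan-2-one; 19 3-methylbut-2-enoyl chloride
Product: 20 (1S,3S,4S,6S)-1-methyl-4-[(3R)-6-methyl-3-(3-methylbut-2-enoyloxy)hepta-1,5-dien-2-yl]-2-oxo-7-oxabicyclo[4.1.0]heptan-3-yl 3-methylbut-2-enoate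
Conditions: 3-methylbut-2-enoyl chloride (3 equiv), pyridine, DMAP (cat.), CH2Cl2, 0 °C to rt
Reagents that add atoms: 3-methylbut-2-enoyl chloride (compound 19), CC(C)=CC(=O)Cl
Why: DMAP-catalysed acylation esterifies both secondary hydroxyls in one operation, pyridine being too weak a base to deconjugate the senecioyl unit, and no stereocentre is touched.

**Compound list**

1 | (R)-(−)-carvone, (5R)-2-methyl-5-(prop-1-en-2-yl)cyclohex-2-en-1-one | C=C(C)[C@@H]1CC=C(C)C(=O)C1 | starting material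
2 | (5R)-5-(3-chloroprop-1-en-2-yl)-2-methylcyclohex-2-en-1-one | C=C(CCl)[C@@H]1CC=C(C)C(=O)C1 | intermediate
3 | 2-[(1R)-4-methyl-5-oxocyclohex-3-en-1-yl]prop-2-en-1-yl acetate | C=C(COC(C)=O)[C@@H]1CC=C(C)C(=O)C1 | intermediate
4 | (5R)-5-(3-hydroxyprop-1-en-2-yl)-2-methylcyclohex-2-en-1-one | C=C(CO)[C@@H]1CC=C(C)C(=O)C1 | intermediate
5 | 2-[(1R)-4-methyl-5-oxocyclohex-3-en-1-yl]prop-2-enal | C=C(C=O)[C@@H]1CC=C(C)C(=O)C1 | intermediate
6 | allylmagnesium bromide | C=CC[Mg]Br | starting material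
7 | B-allyldiisopinocampheylborane (both Ipc groups from (−)-α-pinene) | C=CCB([C@H]1C[C@H]2C[C@H](C2(C)C)[C@@H]1C)[C@H]1C[C@H]2C[C@H](C2(C)C)[C@@H]1C | intermediate
8 | (3R)-2-[(1R)-4-methyl-5-oxocyclohex-3-en-1-yl]hexa-1,5-dien-3-yl diisopinocampheylborinate | C=C([C@@H](CC=C)OB([C@H]1C[C@H]2C[C@H](C2(C)C)[C@@H]1C)[C@H]1C[C@H]2C[C@H](C2(C)C)[C@@H]1C)[C@@H]1CC=C(C)C(=O)C1 | intermediate
9 | (5R)-5-[(3R)-3-hydroxyhexa-1,5-dien-2-yl]-2-methylcyclohex-2-en-1-one | C=C([C@@H](CC=C)O)[C@@H]1CC=C(C)C(=O)C1 | intermediate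
10 | (5R)-5-[(3R)-3-(tert-butyldimethylsilyloxy)hexa-1,5-dien-2-yl]-2-methylcyclohex-2-en-1-one | C=C([C@@H](CC=C)O[Si](C)(C)C(C)(C)C)[C@@H]1CC=C(C)C(=O)C1 | intermediate
11 | 2-methylbut-2-ene | CC=C(C)C | starting material
12 | (5R)-5-[(3R)-3-(tert-butyldimethylsilyloxy)-6-methylhepta-1,5-dien-2-yl]-2-methylcyclohex-2-en-1-one | C=C([C@@H](CC=C(C)C)O[Si](C)(C)C(C)(C)C)[C@@H]1CC=C(C)C(=O)C1 | intermediate
13 | (1R,5R)-5-[(3R)-3-(tert-butyldimethylsilyloxy)-6-methylhepta-1,5-dien-2-yl]-2-methylcyclohex-2-en-1-ol (OH cis to side chain) | C=C([C@@H](CC=C(C)C)O[Si](C)(C)C(C)(C)C)[C@@H]1CC=C(C)[C@H](O)C1 | intermediate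
14 | (1R,2R,4S,6S)-4-[(3R)-3-(tert-butyldimethylsilyloxy)-6-methylhepta-1,5-dien-2-yl]-1-methyl-7-oxabicyclo[4.1.0]heptan-2-ol (oxirane, OH and side chain all cis) | C=C([C@@H](CC=C(C)C)O[Si](C)(C)C(C)(C)C)[C@@H]1C[C@@H]2O[C@]2(C)[C@H](O)C1 | intermediate
15 | (1S,4R,6S)-4-[(3R)-3-(tert-butyldimethylsilyloxy)-6-methylhepta-1,5-dien-2-yl]-1-methyl-7-oxabicyclo[4.1.0]heptan-2-one (oxirane cis to side chain) | C=C([C@@H](CC=C(C)C)O[Si](C)(C)C(C)(C)C)[C@@H]1C[C@@H]2O[C@]2(C)C(=O)C1 | intermediate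
16 | potassium enolate of 15 (C1=C6) | C=C([C@@H](CC=C(C)C)O[Si](C)(C)C(C)(C)C)[C@@H]1C[C@@H]2O[C@]2(C)C([O-])=C1.[K+] | intermediate
17 | (1S,3S,4S,6S)-4-[(3R)-3-(tert-butyldimethylsilyloxy)-6-methylhepta-1,5-dien-2-yl]-3-hydroxy-1-methyl-7-oxabicyclo[4.1.0]heptan-2-one (C6–OH trans to side chain and oxirane) | C=C([C@@H](CC=C(C)C)O[Si](C)(C)C(C)(C)C)[C@@H]1C[C@@H]2O[C@]2(C)C(=O)[C@H]1O | intermediate
18 | (1S,3S,4S,6S)-3-hydroxy-4-[(3R)-3-hydroxy-6-methylhepta-1,5-dien-2-yl]-1-methyl-7-oxabicyclo[4.1.0]heptan-2-one | C=C([C@@H](CC=C(C)C)O)[C@@H]1C[C@@H]2O[C@]2(C)C(=O)[C@H]1O | intermediate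
19 | 3-methylbut-2-enoyl chloride | CC(C)=CC(=O)Cl | starting material
20 | CNP0140369.1, (1S,3S,4S,6S)-1-methyl-4-[(3R)-6-methyl-3-(3-methylbut-2-enoyloxy)hepta-1,5-dien-2-yl]-2-oxo-7-oxabicyclo[4.1.0]heptan-3-yl 3-methylbut-2-enoate | C=C([C@@H](CC=C(C)C)OC(=O)C=C(C)C)[C@@H]1C[C@@H]2O[C@]2(C)C(=O)[C@H]1OC(=O)C=C(C)C | target

**Step count and risks**

Total steps: 13. Longest linear sequence: 13 steps (1 to 20).

Most likely to fail, step 5 (the allylborane may also attack the ring ketone, or facial control at C3′ may be incomplete). The fallback sets out from 5 and comes back at 13. Aldehyde 5 is coupled instead in a chelate-controlled acetate aldol addition with the titanium enolate of (4S)-3-acetyl-4-isopropyl-1,3-thiazolidine-2-thione (TiCl4, i-Pr2NEt, CH2Cl2, −78 °C). This gives the chromatographically purifiable (3′R) aldol adduct F1. TBSOTf/2,6-lutidine converts it to the silyl ether F2. i-Bu2AlH (CH2Cl2, −78 °C) then releases the auxiliary to leave the aldehyde and at the same time reduces the ring enone by axial hydride delivery to the cis allylic alcohol, giving the hydroxy aldehyde F3. Wittig olefination with Ph3P=CMe2 (from i-PrPPh3I and n-BuLi, THF, −78 to 0 °C) installs the isopropylidene group and gives 13, so steps 5 to 8 are bypassed.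

Second, step 11 (the epoxy ketone enolate 16 may decompose, or hydroxylation may be unselective). The fallback sets out from 12 and comes back at 18. The C6 oxygen is introduced before the oxirane exists: KN(SiMe3)2 (THF, −78 °C) converts 12 to its cross-conjugated dienolate, which the same oxaziridine hydroxylates anti to the side chain to give the trans ketol F4. TBSOTf/2,6-lutidine gives the bis-silyl ether F5. Luche reduction (NaBH4, CeCl3·7H2O, MeOH; axial attack, all-equatorial product) gives the allylic alcohol F6. VO(acac)2/t-BuOOH epoxidises syn to the C1 hydroxyl to give the epoxy alcohol F7. Dess–Martin oxidation gives the epoxy ketone F8, and HF·pyridine removes both silyl groups to give 18.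

Third, step 13 (incomplete acylation of the hindered C3′ alcohol, or damage to the free ketol under the acylation conditions). The fallback sets out from 17 and comes back at 20. The esters are installed one at a time: 3-methylbut-2-enoyl chloride/pyridine/DMAP acylates the C6 hydroxyl of 17 to give the mono-ester F9. HF·pyridine frees the C3′ alcohol to give the hydroxy ester F10. A Yamaguchi esterification (3-methylbut-2-enoic acid, 2,4,6-trichlorobenzoyl chloride, Et3N, DMAP, toluene, rt) then gives 20.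

**Further compounds**

F1 | step 5 | (5R)-5-[(3R)-3-hydroxy-5-oxo-5-[(4S)-4-isopropyl-2-thioxo-1,3-thiazolidin-3-yl]pent-1-en-2-yl]-2-methylcyclohex-2-en-1-one | C=C([C@@H](CC(=O)N1[C@@H](C(C)C)CSC1=S)O)[C@@H]1CC=C(C)C(=O)C1
F2 | step 5 | (5R)-5-[(3R)-3-(tert-butyldimethylsilyloxy)-5-oxo-5-[(4S)-4-isopropyl-2-thioxo-1,3-thiazolidin-3-yl]pent-1-en-2-yl]-2-methylcyclohex-2-en-1-one | C=C([C@@H](CC(=O)N1[C@@H](C(C)C)CSC1=S)O[Si](C)(C)C(C)(C)C)[C@@H]1CC=C(C)C(=O)C1
F3 | step 5 | (3R)-3-(tert-butyldimethylsilyloxy)-4-[(1R,5R)-5-hydroxy-4-methylcyclohex-3-en-1-yl]pent-4-enal | C=C([C@@H](CC=O)O[Si](C)(C)C(C)(C)C)[C@@H]1CC=C(C)[C@H](O)C1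
F4 | step 11 | (5S,6S)-5-[(3R)-3-(tert-butyldimethylsilyloxy)-6-methylhepta-1,5-dien-2-yl]-6-hydroxy-2-methylcyclohex-2-en-1-one (5,6-trans) | C=C([C@@H](CC=C(C)C)O[Si](C)(C)C(C)(C)C)[C@@H]1CC=C(C)C(=O)[C@H]1O
F5 | step 11 | (5S,6S)-6-(tert-butyldimethylsilyloxy)-5-[(3R)-3-(tert-butyldimethylsilyloxy)-6-methylhepta-1,5-dien-2-yl]-2-methylcyclohex-2-en-1-one | C=C([C@@H](CC=C(C)C)O[Si](C)(C)C(C)(C)C)[C@@H]1CC=C(C)C(=O)[C@H]1O[Si](C)(C)C(C)(C)C
F6 | step 11 | (1S,5S,6S)-6-(tert-butyldimethylsilyloxy)-5-[(3R)-3-(tert-butyldimethylsilyloxy)-6-methylhepta-1,5-dien-2-yl]-2-methylcyclohex-2-en-1-ol (C1–OH cis to side chain) | C=C([C@@H](CC=C(C)C)O[Si](C)(C)C(C)(C)C)[C@@H]1CC=C(C)[C@H](O)[C@H]1O[Si](C)(C)C(C)(C)C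
F7 | step 11 | (1R,2R,3S,4S,6S)-3-(tert-butyldimethylsilyloxy)-4-[(3R)-3-(tert-butyldimethylsilyloxy)-6-methylhepta-1,5-dien-2-yl]-1-methyl-7-oxabicyclo[4.1.0]heptan-2-ol | C=C([C@@H](CC=C(C)C)O[Si](C)(C)C(C)(C)C)[C@@H]1C[C@@H]2O[C@]2(C)[C@H](O)[C@H]1O[Si](C)(C)C(C)(C)C
F8 | step 11 | (1S,3S,4S,6S)-3-(tert-butyldimethylsilyloxy)-4-[(3R)-3-(tert-butyldimethylsilyloxy)-6-methylhepta-1,5-dien-2-yl]-1-methyl-7-oxabicyclo[4.1.0]heptan-2-one | C=C([C@@H](CC=C(C)C)O[Si](C)(C)C(C)(C)C)[C@@H]1C[C@@H]2O[C@]2(C)C(=O)[C@H]1O[Si](C)(C)C(C)(C)C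
F9 | step 13 | (1S,3S,4S,6S)-4-[(3R)-3-(tert-butyldimethylsilyloxy)-6-methylhepta-1,5-dien-2-yl]-1-methyl-2-oxo-7-oxabicyclo[4.1.0]heptan-3-yl 3-methylbut-2-enoate | C=C([C@@H](CC=C(C)C)O[Si](C)(C)C(C)(C)C)[C@@H]1C[C@@H]2O[C@]2(C)C(=O)[C@H]1OC(=O)C=C(C)C
F10 | step 13 | (1S,3S,4S,6S)-4-[(3R)-3-hydroxy-6-methylhepta-1,5-dien-2-yl]-1-methyl-2-oxo-7-oxabicyclo[4.1.0]heptan-3-yl 3-methylbut-2-enoate | C=C([C@@H](CC=C(C)C)O)[C@@H]1C[C@@H]2O[C@]2(C)C(=O)[C@H]1OC(=O)C=C(C)C
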